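The side chain is cut back to C1'–C4'. The trans, trisubstituted C2'–C3' oxirane carries at C3' a methylene (C4') that can be held for a time as CH2OH. This turns the C2'=C3' alkene of a 7-O-allyl ether on the coumarin (benzene ring and fused pyranone both left untouched) into an (E)-allylic alcohol. A titanium tartrate epoxidation then makes both C–O bonds of the three-membered ring and the C2' and C3' stereocentres in one operation. The precursor is (E)-7-(4-hydroxy-3-methylbut-2-enyloxy)-8-methoxycoumarin. Afterwards the C4' oxygen is exchanged for carbon, C5' becomes an aldehyde, and the 2-methylpropenyl group is added under ligand control.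

Key step: step 3

Assumption: side-chain atoms are labelled C1' (ether methylene) to C7' (dimethyl-bearing alkene carbon); 1, 2, 7 and 11 are taken as catalogue compounds, and the sense of both asymmetric steps would be confirmed by Mosher ester analysis before material is committed.

Step 1
Reactants: 1 7-hydroxy-8-methoxycoumarin; 2 1-bromo-3-methylbut-2-ene (prenyl bromide)
Product: 3 8-methoxy-7-[(3-methylbut-2-en-1-yl)oxy]coumarin
Conditions: K2CO3, acetone, reflux
Reagents that add atoms: none
Why: Williamson ether synthesis: the phenoxide formed by K2CO3 displaces the primary allylic bromide by SN2 at its unsubstituted terminus, and the lactone is inert to carbonate in acetone.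

Step 2
Reactants: 3 8-methoxy-7-[(3-methylbut-2-en-1-yl)oxy]coumarin
Product: 4 (E)-7-[(4-hydroxy-3-methylbut-2-en-1-yl)oxy]-8-methoxycoumarin
Conditions: SeO2 (20 mol %), t-BuOOH (70% aq., 3 equiv), salicylic acid (10 mol %), CH2Cl2, rt
Reagents that add atoms: selenium dioxide, O=[Se]=O; tert-butyl hydroperoxide, CC(C)(C)OO (terminal oxidant that restores the selenium oxide)
Why: Selenium dioxide allylic oxidation (ene reaction followed by [2,3]-sigmatropic shift, run catalytically with t-BuOOH) attacks the methyl group trans to the chain on the more substituted alkene carbon and should give the E allylic alcohol without moving the alkene, the run being stopped before much enal builds up (any enal can be returned to 4 by Luche reduction).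

Step 3
Reactants: 4 (E)-7-[(4-hydroxy-3-methylbut-2-en-1-yl)oxy]-8-methoxycoumarin
Product: 5 7-{[(2R,3R)-3-(hydroxymethyl)-3-methyloxiran-2-yl]methoxy}-8-methoxycoumarin
Conditions: Ti(OiPr)4 (10 mol %), D-(−)-diethyl tartrate (12 mol %), t-BuOOH (2 equiv, in decane), 4 Å MS, CH2Cl2, −20 °C; non-basic work-up
Reagents that add atoms: tert-butyl hydroperoxide, CC(C)(C)OO
Why: Ligand exchange places the alkoxide of 4 and the tert-butyl peroxide on the dimeric titanium tartrate, and the distal peroxide oxygen is then passed to the C2'=C3' alkene in one concerted, intramolecular event. The closest known reaction type is the Sharpless asymmetric epoxidation of (E)-2-methylalk-2-en-1-ols under catalytic molecular-sieve conditions, one of its best substrate classes. The oxirane closes by [2+1] oxygen-atom transfer: the C2'–O and C3'–O bonds form on the same alkene face at the same time, so no open-chain intermediate exists that could rotate. C2' and C3' are both set by the tartrate, the D-(−) ester sending oxygen to the face that gives 2'R,3'R (the mirror image of the 2S,3S outcome of the L-(+) ester with (E)-2-methylalk-2-enols), while their trans relation (C1' anti to C4') is inherited from the E alkene of step 2. The step needs chemoselectivity for this alkene over the pyranone C3–C4 alkene and enantiofacial control; the first follows because only an alkene held next to a titanium-bound alkoxide is oxidised and the pyranone alkene is electron-poor, the second because the C4' hydroxyl anchors the substrate in the chiral pocket.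

Step 4
Reactants: 5 7-{[(2R,3R)-3-(hydroxymethyl)-3-methyloxiran-2-yl]methoxy}-8-methoxycoumarin
Product: 6 [(2R,3R)-3-{[(8-methoxy-2-oxo-2H-chromen-7-yl)oxy]methyl}-2-methyloxiran-2-yl]methyl trifluoromethanesulfonate
Conditions: Tf2O, 2,6-lutidine, CH2Cl2, −78 °C; crude product used at once
Reagents that add atoms: trifluoromethanesulfonic anhydride, O=S(=O)(OS(=O)(=O)C(F)(F)F)C(F)(F)F
Why: Sulfonylation of a primary alcohol with triflic anhydride and a hindered pyridine base at −78 °C, where neither the oxirane nor the lactone carbonyl competes; no stereocentre is touched and the triflate is carried on without storage.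

Step 5
Reactants: 6 epoxy triflate; 7 vinylmagnesium bromide
Product: 8 8-methoxy-7-{[(2R,3R)-3-methyl-3-(prop-2-en-1-yl)oxiran-2-yl]methoxy}coumarin
Conditions: (CH2=CH)2CuMgBr [from 7 (3 equiv) and CuBr·SMe2 (1.5 equiv), THF, −78 °C]; then 6, −78 → −40 °C; aq. NH4Cl
Reagents that add atoms: none
Why: Copper-mediated SN2 coupling of a primary alkyl triflate with a Gilman-type divinylcuprate: at −78 °C the triflate at C4' is by far the fastest electrophile (vinylcuprates add only sluggishly to a 7-alkoxy-deactivated coumarin enoate and to a trisubstituted oxirane, and no free Grignard reagent remains for the lactone), so C2' and C3' stay as set.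

Step 6
Reactants: 8 8-methoxy-7-{[(2R,3R)-3-methyl-3-(prop-2-en-1-yl)oxiran-2-yl]methoxy}coumarin
Product: 10 2-[(2R,3R)-3-{[(8-methoxy-2-oxo-2H-chromen-7-yl)oxy]methyl}-2-methyloxiran-2-yl]acetaldehyde, via vicinal diol 9 (not isolated)
Conditions: OsO4 (2 mol %), NaIO4 (4 equiv), 2,6-lutidine (2 equiv), 1,4-dioxane–H2O (3:1), 0 °C → rt; crude aldehyde used directly
Reagents that add atoms: osmium tetroxide, O=[Os](=O)(=O)=O; sodium periodate, [Na+].[O-]I(=O)(=O)=O (restores the oxo ligands of osmium)
Why: Lemieux–Johnson oxidative cleavage with a 2,6-lutidine buffer: OsO4 dihydroxylates the monosubstituted terminal alkene much faster than the electron-poor pyranone C3–C4 alkene and periodate then cleaves the glycol, so the β,γ-epoxy aldehyde is released near neutrality without passing through an enol ether, enol or enolate that could open the oxirane, and it is used crude at once.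

Step 7
Reactants: 10 β,γ-epoxy aldehyde; 11 1-bromo-2-methylprop-1-ene
Product: 12 7-{[(2R,3R)-3-[(2R)-2-hydroxy-4-methylpent-3-en-1-yl]-3-methyloxiran-2-yl]methoxy}-8-methoxycoumarin
Conditions: CrCl2 (10 mol %), chiral oxazoline–sulfonamide ligand (11 mol %), 1,8-bis(dimethylamino)naphthalene (11 mol %), NiCl2·(2,9-dimethyl-1,10-phenanthroline) (5 mol %), Mn (2 equiv), Zr(Cp)2Cl2 (1.2 equiv), LiCl (2 equiv), MeCN, rt
Reagents that add atoms: none
Why: Catalytic asymmetric Nozaki–Hiyama–Kishi reaction: the nickel co-catalyst inserts into the alkenyl bromide and passes the alkenyl group to chromium, whose complex with the ligand N-[2-(4-isopropyl-4,5-dihydro-1,3-oxazol-2-yl)-6-methylphenyl]methanesulfonamide (the antipode chosen that sends the alkenyl group to the Si face of the aldehyde) adds it only to the aldehyde under neutral conditions that lactone, oxirane and enoate tolerate, so C5' (R) is set under reagent control.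

Compound list
1 | 7-hydroxy-8-methoxy-2H-chromen-2-one (7-hydroxy-8-methoxycoumarin) | COc1c(O)ccc2ccc(=O)oc12 | starting material
2 | 1-bromo-3-methylbut-2-ene (prenyl bromide) | CC(C)=CCBr | starting material
3 | 8-methoxy-7-[(3-methylbut-2-en-1-yl)oxy]-2H-chromen-2-one | COc1c(OCC=C(C)C)ccc2ccc(=O)oc12 | intermediate
4 | 7-{[(2E)-4-hydroxy-3-methylbut-2-en-1-yl]oxy}-8-methoxy-2H-chromen-2-one | COc1c(OC/C=C(\C)CO)ccc2ccc(=O)oc12 | intermediate
5 | 7-{[(2R,3R)-3-(hydroxymethyl)-3-methyloxiran-2-yl]methoxy}-8-methoxy-2H-chromen-2-one | COc1c(OC[C@H]2O[C@]2(C)CO)ccc2ccc(=O)oc12 | intermediate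
6 | [(2R,3R)-3-{[(8-methoxy-2-oxo-2H-chromen-7-yl)oxy]methyl}-2-methyloxiran-2-yl]methyl trifluoromethanesulfonate | COc1c(OC[C@H]2O[C@]2(C)COS(=O)(=O)C(F)(F)F)ccc2ccc(=O)oc12 | intermediate
7 | vinylmagnesium bromide (ethenylmagnesium bromide) | C=C[Mg]Br | starting material
8 | 8-methoxy-7-{[(2R,3R)-3-methyl-3-(prop-2-en-1-yl)oxiran-2-yl]methoxy}-2H-chromen-2-one | COc1c(OC[C@H]2O[C@]2(C)CC=C)ccc2ccc(=O)oc12 | intermediate
9 | 7-{[(2R,3R)-3-(2,3-dihydroxypropyl)-3-methyloxiran-2-yl]methoxy}-8-methoxy-2H-chromen-2-one (both configurations at the new carbinol; not isolated) | COc1c(OC[C@H]2O[C@]2(C)CC(O)CO)ccc2ccc(=O)oc12 | intermediate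
10 | 2-[(2R,3R)-3-{[(8-methoxy-2-oxo-2H-chromen-7-yl)oxy]methyl}-2-methyloxiran-2-yl]acetaldehyde | COc1c(OC[C@H]2O[C@]2(C)CC=O)ccc2ccc(=O)oc12 | intermediate
11 | 1-bromo-2-methylprop-1-ene | CC(C)=CBr | starting material
12 | 7-{[(2R,3R)-3-[(2R)-2-hydroxy-4-methylpent-3-en-1-yl]-3-methyloxiran-2-yl]methoxy}-8-methoxy-2H-chromen-2-one | COc1c(OC[C@H]2O[C@]2(C)C[C@@H](O)C=C(C)C)ccc2ccc(=O)oc12 | target

Total step count: 7. Longest linear sequence: 7 steps (1 → 12).

Steps most likely to fail

Step 6. Once the C5' carbonyl is free, the acidic C4' hydrogens invite β-elimination that opens the oxirane (E1cB), and the aqueous buffer gives this time to happen; competing dihydroxylation of the pyranone alkene is a lesser concern. The fallback avoids the aldehyde and sets out from 6. 3-Methylbut-2-enal and propane-1,3-dithiol (BF3·OEt2, CH2Cl2) give 2-(2-methylprop-1-en-1-yl)-1,3-dithiane F5, which is deprotonated (n-BuLi, THF, −30 °C) to its 2-lithio derivative F6. Triflate 6 is added to this anion at −78 °C, where alkylation at the dithiane carbon should outrun attack on the lactone, to give the C4'-alkylated dithiane F7. Alkylative hydrolysis (MeI, CaCO3, MeCN–H2O) then unmasks the β,γ-epoxy enone F8 without base. Corey–Bakshi–Shibata reduction ((S)-1-methyl-3,3-diphenyltetrahydro-1H,3H-pyrrolo[1,2-c][1,3,2]oxazaborole, catecholborane, toluene, −78 °C; alkenyl as the large group) should give the 5'R alcohol, and the route is rejoined at 12.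

Step 5. The cuprate may add to the coumarin enoate or open the oxirane, or substitution at the hindered C4' may be too slow and let the triflate decompose. The fallback replaces the organometallic substitution by carbonyl chemistry and sets out from 5. Buffered Dess–Martin oxidation (NaHCO3, CH2Cl2, 0 °C) gives the epoxy aldehyde F1, which has no α-hydrogen. Wittig methylenation (Ph3P=CH2 from Ph3PCH3Br and KN(SiMe3)2, THF, −78 → 0 °C) gives the vinyl epoxide F2. Hydroboration with 9-BBN (THF, 0 °C → rt) places boron on the terminal carbon to give the alkylborane F3, which is oxidised in the same flask (NaBO3·4H2O) to the 3,4-epoxy alcohol F4. A second buffered Dess–Martin oxidation returns the route to 10 under anhydrous conditions.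

Step 7. Facial selectivity at C5' may be insufficient, and the Lewis acidic chloride-rich medium may erode the aldehyde before it is captured. The fallback sets out from 10. The coupling with 11 is run without chiral ligand (CrCl2, NiCl2 (cat.), DMSO, rt) to give the alcohol F9 as a mixture of C5' epimers. Buffered Dess–Martin oxidation converts the mixture into the enone F8, and the oxazaborolidine-catalysed reduction described for the first fallback sets C5' and rejoins the route at 12.

Further compounds
F1 | step 5 | (2S,3R)-3-{[(8-methoxy-2-oxo-2H-chromen-7-yl)oxy]methyl}-2-methyloxirane-2-carbaldehyde | COc1c(OC[C@H]2O[C@]2(C)C=O)ccc2ccc(=O)oc12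
F2 | step 5 | 7-{[(2R,3R)-3-ethenyl-3-methyloxiran-2-yl]methoxy}-8-methoxy-2H-chromen-2-one | COc1c(OC[C@H]2O[C@]2(C)C=C)ccc2ccc(=O)oc12
F3 | step 5 | 9-{2-[(2R,3R)-3-{[(8-methoxy-2-oxo-2H-chromen-7-yl)oxy]methyl}-2-methyloxiran-2-yl]ethyl}-9-borabicyclo[3.3.1]nonane (not isolated) | COc1c(OC[C@H]2O[C@]2(C)CCB3C4CCCC3CCC4)ccc2ccc(=O)oc12
F4 | step 5 | 7-{[(2R,3R)-3-(2-hydroxyethyl)-3-methyloxiran-2-yl]methoxy}-8-methoxy-2H-chromen-2-one | COc1c(OC[C@H]2O[C@]2(C)CCO)ccc2ccc(=O)oc12
F5 | step 6 | 2-(2-methylprop-1-en-1-yl)-1,3-dithiane | CC(C)=CC1SCCCS1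
F6 | step 6 | 2-lithio-2-(2-methylprop-1-en-1-yl)-1,3-dithiane (not isolated) | [Li]C1(C=C(C)C)SCCCS1
F7 | step 6 | 8-methoxy-7-{[(2R,3R)-3-methyl-3-{[2-(2-methylprop-1-en-1-yl)-1,3-dithian-2-yl]methyl}oxiran-2-yl]methoxy}-2H-chromen-2-one | COc1c(OC[C@H]2O[C@]2(C)CC3(C=C(C)C)SCCCS3)ccc2ccc(=O)oc12
F8 | step 6 | 8-methoxy-7-{[(2R,3R)-3-methyl-3-(4-methyl-2-oxopent-3-en-1-yl)oxiran-2-yl]methoxy}-2H-chromen-2-one | COc1c(OC[C@H]2O[C@]2(C)CC(=O)C=C(C)C)ccc2ccc(=O)oc12
F9 | step 7 | 7-{[(2R,3R)-3-(2-hydroxy-4-methylpent-3-en-1-yl)-3-methyloxiran-2-yl]methoxy}-8-methoxy-2H-chromen-2-one, mixture of C5' epimers | COc1c(OC[C@H]2O[C@]2(C)CC(O)C=C(C)C)ccc2ccc(=O)oc12
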